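**Retrosynthetic overview**
1. The last cuts are the seven O-benzyl groups (BCl3/pentamethylbenzene) and the ring A aryl–vinyl bond (Mizoroki–Heck reaction of a C-4 bromide with 4-(benzyloxy)styrene).
2. The dihydrofuran on ring A (the resorcinol ring that carries the styryl arm) is opened at C-2–C-3: enantioselective intramolecular C–H insertion of a diaryl rhodium carbenoid, then cis-to-trans equilibration at C-2. The diaryl ketone behind it comes from the ring B aryl bromide and a ring A aldehyde.
3. The dihydrofuran on ring B (the catechol ring) is cut at O-1–C-2 and C-3a–C-3 together: enantioselective rhodium-carbenoid [3+2] annulation of a ring B ortho-quinone diazide with resveratrol tribenzyl ether.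
4. Enabling feature: in the ring B dihydrobenzofuran the phenolic oxygen O-1 and its neighbouring ring carbon C-3a (the O-1–C-7a–C-3a unit) can be stored as a 6-diazocyclohexa-2,4-dien-1-one, a one-oxygen/one-carbon dipole equivalent. The stilbene C=C is polarised by its 4-alkoxyphenyl end, which decides which carbon takes O and which takes C.
5. Order of ring formation: dihydrofuran on ring B (step 5), then dihydrofuran on ring A (step 12); all benzene rings are bought.

Key step: step 5

Assumption: the sense of induction of Rh2(S-TCPTTL)4 (step 5) is taken to give the configurations drawn; if a first run shows the opposite sense, the enantiomeric catalyst is used with no other change. Rh2(PTAD)4 (step 12) is used as the enantiomer that delivers the drawn configuration, as checked in a first run.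

Abbreviations: Bn = benzyl; RB = the (2R,3R)-7-(benzyloxy)-3-[3,5-bis(benzyloxy)phenyl]-2-[4-(benzyloxy)phenyl]-2,3-dihydro-1-benzofuran-5-yl group of compound 9; Rh2(S-TCPTTL)4 = dirhodium tetrakis[N-tetrachlorophthaloyl-(S)-tert-leucinate]; Rh2(PTAD)4 = dirhodium tetrakis[N-phthaloyl-(1-adamantyl)glycinate].

**Route**

Step 1
Reactants: 1 2-(benzyloxy)phenol
Product: 2 2-(benzyloxy)-4-bromophenol
Conditions: NBS (1.0 equiv), MeCN, 0 °C
Reagents that add atoms: N-bromosuccinimide, O=C1CCC(=O)N1Br
Why: Electrophilic aromatic bromination is directed by the free hydroxyl, the stronger donor, to its para position, which blocks that site and leaves one ortho position open.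

Step 2
Reactants: 2 2-(benzyloxy)-4-bromophenol
Product: 3 2-(benzyloxy)-4-bromo-6-nitrophenol
Conditions: HNO3 (65%, 1.05 equiv), AcOH, 10 °C
Reagents that add atoms: nitric acid, O[N+](=O)[O-]
Why: Electrophilic nitration of the para-blocked phenol should go to the only free position ortho to the hydroxyl, the carbon that later becomes C-3a of the ring B dihydrobenzofuran.

Step 3
Reactants: 3 2-(benzyloxy)-4-bromo-6-nitrophenol
Product: 5 2-(benzyloxy)-4-bromo-6-diazocyclohexa-2,4-dien-1-one, via 2-amino-6-(benzyloxy)-4-bromophenol 4 (not isolated)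
Conditions: H2 (1 atm), Pt/C (5 wt%, sulfided), EtOAc, rt; filter under argon; t-BuONO (1.2 equiv), AcOH (cat.), 0 °C, dark
Reagents that add atoms: tert-butyl nitrite, CC(C)(C)ON=O
Why: Chemoselective catalytic hydrogenation over sulfided Pt/C reduces the nitro group without touching the aryl bromide or the benzyl ether, and diazotisation of the ortho-aminophenol with an alkyl nitrite gives, after loss of the phenolic proton, the neutral ortho-quinone diazide.

Step 4
Reactants: 6 resveratrol
Product: 7 (E)-1,3-bis(benzyloxy)-5-{2-[4-(benzyloxy)phenyl]ethenyl}benzene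
Conditions: BnBr (3.6 equiv), K2CO3, DMF, 60 °C
Reagents that add atoms: benzyl bromide, BrCc1ccccc1
Why: Williamson ether synthesis on all three phenols removes every O–H that could intercept a carbenoid and leaves the E double bond untouched.

Step 5
Reactants: 5 2-(benzyloxy)-4-bromo-6-diazocyclohexa-2,4-dien-1-one; 7 (E)-1,3-bis(benzyloxy)-5-{2-[4-(benzyloxy)phenyl]ethenyl}benzene (2 equiv)
Product: 9 (2R,3R)-7-(benzyloxy)-3-[3,5-bis(benzyloxy)phenyl]-2-[4-(benzyloxy)phenyl]-5-bromo-2,3-dihydro-1-benzofuran, via phenoxide/benzyl-cation zwitterion 8 (not isolated)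
Conditions: Rh2(S-TCPTTL)4 (1 mol%), PhCF3, 0 °C to rt, slow addition of 5 over 4 h, dark
Reagents that add atoms: none
Why: Proposed new method: Rh2(S-TCPTTL)4 (a divalent rhodium carboxylate dimer) takes N2 from 5 and gives an electrophilic quinoid carbenoid at the diazo carbon; the stilbene carbon that carries the 3,5-bis(benzyloxy)phenyl ring attacks it, the positive charge settles on the carbon next to the 4-(benzyloxy)phenyl ring, and loss of rhodium re-aromatises ring B to the phenoxide of zwitterion 8, which closes through oxygen. The closest known reaction type is the dirhodium-catalysed formal [3+2] annulation of cyclic 2-diazo-1,3-diones and diazonaphthoquinones with enol ethers and styrenes to dihydrofurans, together with enantioselective carbenoid transfer to alkenes by phthalimido-amino-acid dirhodium catalysts; new here are the monocyclic ortho-quinone diazide, the 1,2-diaryl alkene and the asymmetric induction. The one ring that closes, the dihydrofuran, does so after the intermolecular C–C bond by 5-exo-trig attack of the phenoxide oxygen on the cation written as its para-quinone-methide oxocarbenium form, and aromatisation of ring B drives the sequence. C-3 is set in the C–C bond-forming step, where the chiral carboxylate pocket around the rhodium-bound carbenoid selects the alkene face; C-2 is set in the ring closure, where the two aryl groups take the trans arrangement that the E alkene relays and that is also thermodynamically preferred. Regioselectivity on ring B is fixed by the place of the diazo carbon next to the carbonyl oxygen, regioselectivity on the alkene by the better cation stabilisation of the 4-alkoxyphenyl terminus over the 3,5-dialkoxyphenyl terminus, and chemoselectivity over arene C–H attack, O–H insertion and carbenoid dimerisation by full O-benzylation of 7, its use in excess and slow addition of 5.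

Step 6
Reactants: 10 1,3-bis(benzyloxy)-5-bromobenzene
Product: 11 2,4-bis(benzyloxy)-6-bromobenzaldehyde
Conditions: POCl3, DMF, 0 to 70 °C; aq NaOAc
Reagents that add atoms: N,N-dimethylformamide, CN(C)C=O; water, O
Why: Vilsmeier–Haack formylation should attack the position para to one benzyloxy group and next to bromine in preference to the more hindered site between the two ether groups, as is known for 1-bromo-3,5-dialkoxybenzenes.

Step 7
Reactants: 11 2,4-bis(benzyloxy)-6-bromobenzaldehyde
Product: 12 4-(benzyloxy)-2-bromo-6-hydroxybenzaldehyde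
Conditions: BCl3 (1.05 equiv), CH2Cl2, −78 to −40 °C; H2O
Reagents that add atoms: none
Why: Chelation-controlled Lewis acid dealkylation, in which BCl3 bound to the aldehyde oxygen cleaves only the benzyl ether ortho to the formyl group, makes the two ring A oxygens different.

Step 8
Reactants: 12 4-(benzyloxy)-2-bromo-6-hydroxybenzaldehyde; 13 1-(benzyloxy)-4-(chloromethyl)benzene
Product: 14 4-(benzyloxy)-2-{[4-(benzyloxy)phenyl]methoxy}-6-bromobenzaldehyde
Conditions: K2CO3, n-Bu4NI (cat.), DMF, 60 °C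
Reagents that add atoms: none
Why: Williamson ether synthesis installs the 4-(benzyloxy)benzyl group whose CH2 later becomes C-2 of the ring A dihydrofuran together with its aryl substituent.

Step 9
Reactants: 9 dihydrobenzofuran bromide RB–Br; 14 4-(benzyloxy)-2-{[4-(benzyloxy)phenyl]methoxy}-6-bromobenzaldehyde
Product: 16 [4-(benzyloxy)-2-{[4-(benzyloxy)phenyl]methoxy}-6-bromophenyl](RB)methanol (both epimers at the carbinol carbon), via aryllithium 15 (not isolated)
Conditions: n-BuLi (1.05 equiv), THF, −78 °C; then 14, −78 to −20 °C; H2O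
Reagents that add atoms: none
Why: Bromine–lithium exchange on 9 followed by 1,2-addition of the aryllithium to the aldehyde, which is faster than exchange with the aryl bromide of 14; the carbinol centre forms without control and is removed in the next step.

Step 10
Reactants: 16 diarylmethanol
Product: 17 [4-(benzyloxy)-2-{[4-(benzyloxy)phenyl]methoxy}-6-bromophenyl](RB)methanone
Conditions: Dess–Martin periodinane, CH2Cl2, 0 °C to rt
Reagents that add atoms: none
Why: Dess–Martin oxidation converts the doubly benzylic secondary alcohol into the diaryl ketone under near-neutral conditions that leave the benzylic ethers and both ring B stereocentres alone.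

Step 11
Reactants: 17 diaryl ketone
Product: 18 hydrazone of ketone 17 (E/Z mixture)
Conditions: N2H4·H2O (20 equiv), AcOH (cat.), n-BuOH, 110 °C, sealed tube
Reagents that add atoms: hydrazine (as hydrate), NN
Why: Acid-catalysed condensation of hydrazine with the diaryl ketone (hydrazone formation) is pushed by excess reagent and heat because the carbonyl is flanked by a 2,6-disubstituted ring.

Step 12
Reactants: 18 hydrazone
Product: 20 (2R,3S)-6-(benzyloxy)-2-[4-(benzyloxy)phenyl]-4-bromo-3-(RB)-2,3-dihydro-1-benzofuran (2,3-cis), via diaryldiazomethane 19 (not isolated)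
Conditions: MnO2 (8 equiv), CH2Cl2, 0 °C; filter; Rh2(PTAD)4 (1 mol%, antipode chosen for the (2R,3S) product), CH2Cl2, 0 °C
Reagents that add atoms: none
Why: Dehydrogenation of the hydrazone gives the diaryldiazomethane, whose donor/donor rhodium carbenoid inserts into the activated benzylic C–H bond of the ortho ArCH2O group (intramolecular 1,5 C–H insertion closing the five-membered ring); the chiral carboxylate ligands set C-3 as S and the insertion places the two aryl groups cis, as is known for 2,3-diaryl-2,3-dihydrobenzofurans.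

Step 13
Reactants: 20 cis-dihydrobenzofuran
Product: 21 (2S,3S)-6-(benzyloxy)-2-[4-(benzyloxy)phenyl]-4-bromo-3-(RB)-2,3-dihydro-1-benzofuran (2,3-trans)
Conditions: CF3CO2H (5 equiv), CH2Cl2, 0 °C to rt
Reagents that add atoms: none
Why: Acid-mediated epimerisation at C-2, in which the C-2–O bond ionises reversibly to a 4-alkoxybenzyl cation that recloses to the thermodynamically preferred trans isomer, turns C-2 into S while C-3 is not involved; the ring B dihydrofuran is already trans and should return unchanged.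

Step 14
Reactants: 21 trans-dihydrobenzofuran bromide; 22 1-(benzyloxy)-4-ethenylbenzene
Product: 23 (2S,3S)-6-(benzyloxy)-2-[4-(benzyloxy)phenyl]-4-{(E)-2-[4-(benzyloxy)phenyl]ethenyl}-3-(RB)-2,3-dihydro-1-benzofuran
Conditions: Pd(OAc)2 (5 mol%), P(t-Bu)3·HBF4 (10 mol%), Cy2NMe, 1,4-dioxane, 90 °C
Reagents that add atoms: none
Why: Mizoroki–Heck reaction of the aryl bromide with the styrene, with syn insertion and syn β-hydride elimination, gives the E stilbene; the bulky electron-rich phosphine is chosen for the hindered electron-rich bromide.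

Step 15
Reactants: 23 hepta-O-benzyl ether
Product: 24 5-[(2R,3R)-7-hydroxy-5-{(2S,3S)-6-hydroxy-2-(4-hydroxyphenyl)-4-[(E)-2-(4-hydroxyphenyl)ethenyl]-2,3-dihydro-1-benzofuran-3-yl}-2-(4-hydroxyphenyl)-2,3-dihydro-1-benzofuran-3-yl]benzene-1,3-diol (CNP0172909.1)
Conditions: BCl3 (14 equiv), C6HMe5 (20 equiv), CH2Cl2, −78 °C; MeOH
Reagents that add atoms: none
Why: Lewis acid debenzylation with BCl3 at low temperature, with pentamethylbenzene as a non-basic scavenger for benzyl cations, should remove all seven benzyl groups without hydrogenation, so the stilbene double bond and the four stereocentres are kept.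

**Compound list**
1 | 2-(benzyloxy)phenol | Oc1ccccc1OCc1ccccc1 | starting material
2 | 2-(benzyloxy)-4-bromophenol | Oc1ccc(Br)cc1OCc1ccccc1 | intermediate
3 | 2-(benzyloxy)-4-bromo-6-nitrophenol | Oc1c(OCc2ccccc2)cc(Br)cc1[N+](=O)[O-] | intermediate
4 | 2-amino-6-(benzyloxy)-4-bromophenol | Nc1cc(Br)cc(OCc2ccccc2)c1O | intermediate (not isolated)
5 | 2-(benzyloxy)-4-bromo-6-diazocyclohexa-2,4-dien-1-one (ortho-quinone diazide) | O=C1C(OCc2ccccc2)=CC(Br)=CC1=[N+]=[N-] | intermediate
6 | resveratrol, (E)-5-[2-(4-hydroxyphenyl)ethenyl]benzene-1,3-diol | Oc1ccc(/C=C/c2cc(O)cc(O)c2)cc1 | starting material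
7 | (E)-1,3-bis(benzyloxy)-5-{2-[4-(benzyloxy)phenyl]ethenyl}benzene | C(Oc1ccc(/C=C/c2cc(OCc3ccccc3)cc(OCc3ccccc3)c2)cc1)c1ccccc1 | intermediate
8 | zwitterion: 2-(benzyloxy)-4-bromophenolate carrying at C-6 the 1-[3,5-bis(benzyloxy)phenyl]-2-[4-(benzyloxy)phenyl]ethyl cation (charge on the carbon next to the 4-(benzyloxy)phenyl ring; diarylmethine carbon configured as in 9) | [O-]c1c(OCc2ccccc2)cc(Br)cc1[C@@H](c1cc(OCc2ccccc2)cc(OCc2ccccc2)c1)[CH+]c1ccc(OCc2ccccc2)cc1 | intermediate (not isolated)
9 | (2R,3R)-7-(benzyloxy)-3-[3,5-bis(benzyloxy)phenyl]-2-[4-(benzyloxy)phenyl]-5-bromo-2,3-dihydro-1-benzofuran | Brc1cc(OCc2ccccc2)c2c(c1)[C@@H](c1cc(OCc3ccccc3)cc(OCc3ccccc3)c1)[C@H](c1ccc(OCc3ccccc3)cc1)O2 | intermediate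
10 | 1,3-bis(benzyloxy)-5-bromobenzene | Brc1cc(OCc2ccccc2)cc(OCc2ccccc2)c1 | starting material
11 | 2,4-bis(benzyloxy)-6-bromobenzaldehyde | O=Cc1c(Br)cc(OCc2ccccc2)cc1OCc1ccccc1 | intermediate
12 | 4-(benzyloxy)-2-bromo-6-hydroxybenzaldehyde | O=Cc1c(O)cc(OCc2ccccc2)cc1Br | intermediate
13 | 1-(benzyloxy)-4-(chloromethyl)benzene | ClCc1ccc(OCc2ccccc2)cc1 | starting material
14 | 4-(benzyloxy)-2-{[4-(benzyloxy)phenyl]methoxy}-6-bromobenzaldehyde | O=Cc1c(Br)cc(OCc2ccccc2)cc1OCc1ccc(OCc2ccccc2)cc1 | intermediate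
15 | aryllithium of 9 (Li in place of Br) | [Li]c1cc(OCc2ccccc2)c2c(c1)[C@@H](c1cc(OCc3ccccc3)cc(OCc3ccccc3)c1)[C@H](c1ccc(OCc3ccccc3)cc1)O2 | intermediate (not isolated)
16 | [4-(benzyloxy)-2-{[4-(benzyloxy)phenyl]methoxy}-6-bromophenyl](RB)methanol, both carbinol epimers | OC(c1c(Br)cc(OCc2ccccc2)cc1OCc1ccc(OCc2ccccc2)cc1)c1cc(OCc2ccccc2)c2c(c1)[C@@H](c1cc(OCc3ccccc3)cc(OCc3ccccc3)c1)[C@H](c1ccc(OCc3ccccc3)cc1)O2 | intermediate
17 | [4-(benzyloxy)-2-{[4-(benzyloxy)phenyl]methoxy}-6-bromophenyl](RB)methanone | O=C(c1c(Br)cc(OCc2ccccc2)cc1OCc1ccc(OCc2ccccc2)cc1)c1cc(OCc2ccccc2)c2c(c1)[C@@H](c1cc(OCc3ccccc3)cc(OCc3ccccc3)c1)[C@H](c1ccc(OCc3ccccc3)cc1)O2 | intermediate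
18 | hydrazone of 17 (E/Z mixture) | NN=C(c1c(Br)cc(OCc2ccccc2)cc1OCc1ccc(OCc2ccccc2)cc1)c1cc(OCc2ccccc2)c2c(c1)[C@@H](c1cc(OCc3ccccc3)cc(OCc3ccccc3)c1)[C@H](c1ccc(OCc3ccccc3)cc1)O2 | intermediate
19 | diaryldiazomethane (C=N2 in place of C=O of 17) | [N-]=[N+]=C(c1c(Br)cc(OCc2ccccc2)cc1OCc1ccc(OCc2ccccc2)cc1)c1cc(OCc2ccccc2)c2c(c1)[C@@H](c1cc(OCc3ccccc3)cc(OCc3ccccc3)c1)[C@H](c1ccc(OCc3ccccc3)cc1)O2 | intermediate (not isolated)
20 | (2R,3S)-6-(benzyloxy)-2-[4-(benzyloxy)phenyl]-4-bromo-3-(RB)-2,3-dihydro-1-benzofuran (2,3-cis) | Brc1cc(OCc2ccccc2)cc2c1[C@H](c1cc(OCc3ccccc3)c3c(c1)[C@@H](c1cc(OCc4ccccc4)cc(OCc4ccccc4)c1)[C@H](c1ccc(OCc4ccccc4)cc1)O3)[C@H](c1ccc(OCc3ccccc3)cc1)O2 | intermediate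
21 | (2S,3S)-6-(benzyloxy)-2-[4-(benzyloxy)phenyl]-4-bromo-3-(RB)-2,3-dihydro-1-benzofuran (2,3-trans) | Brc1cc(OCc2ccccc2)cc2c1[C@H](c1cc(OCc3ccccc3)c3c(c1)[C@@H](c1cc(OCc4ccccc4)cc(OCc4ccccc4)c1)[C@H](c1ccc(OCc4ccccc4)cc1)O3)[C@@H](c1ccc(OCc3ccccc3)cc1)O2 | intermediate
22 | 1-(benzyloxy)-4-ethenylbenzene | C=Cc1ccc(OCc2ccccc2)cc1 | starting material
23 | (2S,3S)-6-(benzyloxy)-2-[4-(benzyloxy)phenyl]-4-{(E)-2-[4-(benzyloxy)phenyl]ethenyl}-3-(RB)-2,3-dihydro-1-benzofuran | C(Oc1ccc(/C=C/c2cc(OCc3ccccc3)cc3c2[C@H](c2cc(OCc4ccccc4)c4c(c2)[C@@H](c2cc(OCc5ccccc5)cc(OCc5ccccc5)c2)[C@H](c2ccc(OCc5ccccc5)cc2)O4)[C@@H](c2ccc(OCc4ccccc4)cc2)O3)cc1)c1ccccc1 | intermediate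
24 | 5-[(2R,3R)-7-hydroxy-5-{(2S,3S)-6-hydroxy-2-(4-hydroxyphenyl)-4-[(E)-2-(4-hydroxyphenyl)ethenyl]-2,3-dihydro-1-benzofuran-3-yl}-2-(4-hydroxyphenyl)-2,3-dihydro-1-benzofuran-3-yl]benzene-1,3-diol | Oc1ccc(/C=C/c2cc(O)cc3c2[C@H](c2cc(O)c4c(c2)[C@@H](c2cc(O)cc(O)c2)[C@H](c2ccc(O)cc2)O4)[C@@H](c2ccc(O)cc2)O3)cc1 | target

**Step count and risks**
Total step count: 15. Longest linear sequence: 11 steps (steps 1, 2, 3, 5, 9, 10, 11, 12, 13, 14, 15).

Steps most likely to fail:

Step 5 (proposed method). What may go wrong: the carbenoid may discriminate poorly between the two faces of the 1,2-disubstituted alkene, or be diverted into attack on the electron-rich benzene rings or into dimerisation. Fallback: the two bonds are then made one after the other by known chemistry, with the C-2–C-3 bond formed by carbenoid C–H insertion. Setting out from 2, ortho-formylation (MgCl2, Et3N, paraformaldehyde, MeCN, reflux) should give 3-(benzyloxy)-5-bromo-2-hydroxybenzaldehyde F1. Alkylation with 13 (K2CO3, DMF) should give 3-(benzyloxy)-2-{[4-(benzyloxy)phenyl]methoxy}-5-bromobenzaldehyde F2. Compound 10 and Mg turnings give 3,5-bis(benzyloxy)phenylmagnesium bromide F3, which adds to F2 to give the diarylmethanol F4. Dess–Martin oxidation gives the diaryl ketone F5, and hydrazine hydrate gives the hydrazone F6. MnO2 gives the diaryldiazomethane F7 (not isolated), which with Rh2(PTAD)4 (antipode chosen in a trial run) should undergo enantioselective C–H insertion into the ArCH2O group to give the (2S,3R)-cis-dihydrobenzofuran F8. CF3CO2H equilibrates C-2, and the route is rejoined at 9.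

Step 13. What may go wrong: loss of configuration at the diarylmethine carbons (C-3 of either dihydrobenzofuran) through elimination and re-protonation of the ring-opened cation while C-2 equilibrates, or incomplete equilibration. Fallback: the ring A dihydrofuran is then closed directly in the trans form by a [4+1] annulation of an ortho-quinone methide with a sulfonium ylide, which needs no acid. Setting out from 12 and 9, Boc2O with DMAP converts 12 into 5-(benzyloxy)-3-bromo-2-formylphenyl tert-butyl carbonate F9. Aryllithium 15 (from 9, as in step 9) adds to F9 at −78 °C; the carbonate shifts to the new alkoxide and is expelled on warming, which gives the ortho-quinone methide F10 (not isolated). [4-(Benzyloxy)benzyl]dimethylsulfonium chloride F11 (from 13 and Me2S) is deprotonated with KN(SiMe3)2 to the sulfonium ylide F12, which adds to the methide carbon of F10; the phenoxide then displaces Me2S and closes the trans-dihydrofuran. Because the remote ring B centres exert no control, both trans isomers should form: 21 and its (2R,3R) ring A diastereomer F13. Chromatographic separation returns the route at 21, and steps 8 to 13 are not needed.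

Step 11. What may go wrong: failure of condensation at the carbonyl shielded by the 2,6-disubstituted ring A, or slow reaction with decomposition on prolonged heating. Fallback: the C=N bond is then formed through a nitrile before the carbon is crowded. Setting out from 14, I2 and aqueous NH3 in THF should convert the aldehyde into 4-(benzyloxy)-2-{[4-(benzyloxy)phenyl]methoxy}-6-bromobenzonitrile F14. Aryllithium 15 (from 9) adds to the nitrile, and a MeOH quench gives the N-unsubstituted diaryl ketimine F15. Transimination with N2H4·H2O and AcOH (EtOH, 60 °C) releases ammonia and gives hydrazone 18, where the route is rejoined; steps 9 to 11 are replaced.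

**Further compounds**
F1 | step 5 | 3-(benzyloxy)-5-bromo-2-hydroxybenzaldehyde | O=Cc1cc(Br)cc(OCc2ccccc2)c1O
F2 | step 5 | 3-(benzyloxy)-2-{[4-(benzyloxy)phenyl]methoxy}-5-bromobenzaldehyde | O=Cc1cc(Br)cc(OCc2ccccc2)c1OCc1ccc(OCc2ccccc2)cc1
F3 | step 5 | 3,5-bis(benzyloxy)phenylmagnesium bromide | Br[Mg]c1cc(OCc2ccccc2)cc(OCc2ccccc2)c1
F4 | step 5 | [3,5-bis(benzyloxy)phenyl][3-(benzyloxy)-2-{[4-(benzyloxy)phenyl]methoxy}-5-bromophenyl]methanol | OC(c1cc(OCc2ccccc2)cc(OCc2ccccc2)c1)c1cc(Br)cc(OCc2ccccc2)c1OCc1ccc(OCc2ccccc2)cc1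
F5 | step 5 | [3,5-bis(benzyloxy)phenyl][3-(benzyloxy)-2-{[4-(benzyloxy)phenyl]methoxy}-5-bromophenyl]methanone | O=C(c1cc(OCc2ccccc2)cc(OCc2ccccc2)c1)c1cc(Br)cc(OCc2ccccc2)c1OCc1ccc(OCc2ccccc2)cc1
F6 | step 5 | hydrazone of F5 | NN=C(c1cc(OCc2ccccc2)cc(OCc2ccccc2)c1)c1cc(Br)cc(OCc2ccccc2)c1OCc1ccc(OCc2ccccc2)cc1
F7 | step 5 | diaryldiazomethane from F6 | [N-]=[N+]=C(c1cc(OCc2ccccc2)cc(OCc2ccccc2)c1)c1cc(Br)cc(OCc2ccccc2)c1OCc1ccc(OCc2ccccc2)cc1
F8 | step 5 | (2S,3R)-7-(benzyloxy)-3-[3,5-bis(benzyloxy)phenyl]-2-[4-(benzyloxy)phenyl]-5-bromo-2,3-dihydro-1-benzofuran (2,3-cis) | Brc1cc(OCc2ccccc2)c2c(c1)[C@@H](c1cc(OCc3ccccc3)cc(OCc3ccccc3)c1)[C@@H](c1ccc(OCc3ccccc3)cc1)O2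
F9 | step 13 | 5-(benzyloxy)-3-bromo-2-formylphenyl tert-butyl carbonate | O=Cc1c(Br)cc(OCc2ccccc2)cc1OC(=O)OC(C)(C)C
F10 | step 13 | 3-(benzyloxy)-5-bromo-6-[(RB)methylidene]cyclohexa-2,4-dien-1-one (ortho-quinone methide) | O=C1C=C(OCc2ccccc2)C=C(Br)C1=Cc1cc(OCc2ccccc2)c2c(c1)[C@@H](c1cc(OCc3ccccc3)cc(OCc3ccccc3)c1)[C@H](c1ccc(OCc3ccccc3)cc1)O2
F11 | step 13 | [4-(benzyloxy)benzyl]dimethylsulfonium chloride | C[S+](C)Cc1ccc(OCc2ccccc2)cc1.[Cl-]
F12 | step 13 | [4-(benzyloxy)phenyl](dimethylsulfonio)methanide (sulfonium ylide) | C[S+](C)[CH-]c1ccc(OCc2ccccc2)cc1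
F13 | step 13 | (2R,3R)-6-(benzyloxy)-2-[4-(benzyloxy)phenyl]-4-bromo-3-(RB)-2,3-dihydro-1-benzofuran (trans diastereomer of 21) | Brc1cc(OCc2ccccc2)cc2c1[C@@H](c1cc(OCc3ccccc3)c3c(c1)[C@@H](c1cc(OCc4ccccc4)cc(OCc4ccccc4)c1)[C@H](c1ccc(OCc4ccccc4)cc1)O3)[C@H](c1ccc(OCc3ccccc3)cc1)O2
F14 | step 11 | 4-(benzyloxy)-2-{[4-(benzyloxy)phenyl]methoxy}-6-bromobenzonitrile | N#Cc1c(Br)cc(OCc2ccccc2)cc1OCc1ccc(OCc2ccccc2)cc1
F15 | step 11 | [4-(benzyloxy)-2-{[4-(benzyloxy)phenyl]methoxy}-6-bromophenyl](RB)methanimine | N=C(c1c(Br)cc(OCc2ccccc2)cc1OCc1ccc(OCc2ccccc2)cc1)c1cc(OCc2ccccc2)c2c(c1)[C@@H](c1cc(OCc3ccccc3)cc(OCc3ccccc3)c1)[C@H](c1ccc(OCc3ccccc3)cc1)O2
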